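The C7 hydroxyl oxygen and the lactone ring oxygen sit on carbons that flank C8 (a C7–C8–C9 1,3-dioxygen pattern), so C9 is cut from C8 and delivered from a silicon atom temporarily bonded to O7. One radical cyclisation of a bromomethylsilyl ether onto an enoate makes the C8–C9 bond, closes a 1-oxa-2-silacyclopentane (O7, Si, C9, C8, C7) and relays the C7 configuration to C8. The precursor is the O7-(bromomethyl)dimethylsilyl ether of a methyl (2E,4R)-4-aryl-2-(arylmethyl)-4-hydroxybut-2-enoate, built from vanillin by asymmetric propiolate addition, trans-hydroalumination–iodination and Negishi benzylation. Oxidative excision of silicon, lactonisation onto C9' with C8' equilibration and desilylation finish the target.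

Key step: step 8

Remark: lignan numbering is used (C7 carbinol, C8 lactone β-CH, C9 lactone OCH2, C8' lactone α-CH, C9' carbonyl, C7' benzylic CH2); Ar = 3-methoxy-4-(triisopropylsilyloxy)phenyl.
Remark: the phenols are carried as triisopropylsilyl ethers, because aryl silyl ethers have to outlast basic peroxide (step 9) and an amidine base (step 10), where smaller silyl groups are at risk.
Remark: CIP labels change along the route without any change in space: C7 is S in alkynol 4 (alkynyl outranks aryl) and R from 5 on; C8 is S in silacycle 13 (silicon raises C9) and R in 14 to 17.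
Assumption: (R)-BINOL is taken to steer the alkynylzinc to the Re face of 2 in step 2, by analogy with BINOL–titanium organozinc additions; should the sense prove opposite, (S)-BINOL is used and nothing else changes.

Step 1
Reactants: 1 vanillin
Product: 2 ArCHO (3-methoxy-4-(triisopropylsilyloxy)benzaldehyde)
Conditions: iPr3SiCl, imidazole, DMF, 20 °C
Reagents that add atoms: triisopropylsilyl chloride, CC(C)[Si](Cl)(C(C)C)C(C)C
Why: Imidazole-promoted O-silylation of a phenol (silyl ether formation) should be clean, and the bulky silyl group is chosen for its stability to the later basic steps.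

Step 2
Reactants: 2 ArCHO; 3 methyl propiolate
Product: 4 methyl (S)-4-Ar-4-hydroxybut-2-ynoate
Conditions: (R)-BINOL (40 mol%), Et2Zn, HMPA, CH2Cl2, 20 °C; then Ti(OiPr)4; then 2, 20 °C
Reagents that add atoms: none
Why: BINOL–titanium-mediated enantioselective addition of the zinc acetylide of methyl propiolate to an aromatic aldehyde (asymmetric alkynylation) should set C7 by ligand-controlled attack on the Re face of the aldehyde, and HMPA allows the acetylide to form at room temperature without loss of the propiolate.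

Step 3
Reactants: 4 methyl (S)-4-Ar-4-hydroxybut-2-ynoate
Product: 6 methyl (2Z,4R)-4-Ar-4-hydroxy-2-iodobut-2-enoate, via cyclic alkenylaluminate 5 (not isolated)
Conditions: NaAlH2(OCH2CH2OMe)2, THF, -72 °C; then I2, THF, -72 to -20 °C
Reagents that add atoms: iodine, II
Why: Hydroxyl-directed trans-hydroalumination of a γ-hydroxy ynoate followed by iodinolysis of the C–Al bond with retention should place hydride on C8 and iodine on C8' cis to C7 (ester trans to C7), because aluminium bridges O7 and C8', and the low temperature should spare the ester.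

Step 4
Reactants: 2 ArCHO
Product: 7 ArCH2OH ([3-methoxy-4-(triisopropylsilyloxy)phenyl]methanol)
Conditions: NaBH4, MeOH, 0 °C
Reagents that add atoms: none
Why: Borohydride reduction of an aryl aldehyde to the benzylic alcohol should leave the aryl silyl ether untouched.

Step 5
Reactants: 7 ArCH2OH
Product: 8 ArCH2Cl (3-methoxy-4-(triisopropylsilyloxy)benzyl chloride)
Conditions: N-chlorosuccinimide, PPh3, THF, 0 to 20 °C
Reagents that add atoms: N-chlorosuccinimide, O=C1CCC(=O)N1Cl
Why: Appel-type chlorination (chlorophosphonium activation, displacement by chloride) works under neutral conditions, so the electron-rich benzylic chloride and the silyl ether should survive and the crude chloride can be used at once.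

Step 6
Reactants: 6 methyl (2Z,4R)-4-Ar-4-hydroxy-2-iodobut-2-enoate; 8 ArCH2Cl
Product: 10 methyl (2E,4R)-4-Ar-2-(ArCH2)-4-hydroxybut-2-enoate, via benzylzinc chloride 9 (not isolated)
Conditions: 8, Zn dust, LiCl, THF, 25 °C; then 6, Pd(OAc)2 (2 mol%), SPhos (4 mol%), THF, 25 °C
Reagents that add atoms: none
Why: Zinc insertion into the benzylic chloride followed by Negishi cross-coupling with the alkenyl iodide should replace iodine by the benzyl group with retention of alkene geometry, and with the biarylphosphine catalyst coupling should outpace protonation of the benzylzinc reagent by the free hydroxyl.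

Step 7
Reactants: 10 methyl (2E,4R)-4-Ar-2-(ArCH2)-4-hydroxybut-2-enoate; 11 (bromomethyl)chlorodimethylsilane
Product: 12 methyl (2E,4R)-4-Ar-2-(ArCH2)-4-{[(bromomethyl)dimethylsilyl]oxy}but-2-enoate
Conditions: Et3N, DMAP (cat.), CH2Cl2, 0 °C
Reagents that add atoms: none
Why: Base-mediated O-silylation of the secondary allylic alcohol with a chlorosilane should install the tether without touching C7 or the alkene, and the hydrolytically labile ether is carried on without storage.

Step 8
Reactants: 12 methyl (2E,4R)-4-Ar-2-(ArCH2)-4-{[(bromomethyl)dimethylsilyl]oxy}but-2-enoate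
Product: 13 methyl 3-Ar-2-[(4S,5R)-5-Ar-2,2-dimethyl-1-oxa-2-silacyclopentan-4-yl]propanoate (both C2 epimers)
Conditions: Bu3SnH (1.3 equiv, syringe pump), AIBN (10 mol%), toluene (0.01 M), 85 °C
Reagents that add atoms: none
Why: Bromine abstraction by the stannyl radical gives the α-silyl primary radical C9, which adds to the enoate β-carbon C8, and the ester-stabilised C8' radical then takes hydrogen from Bu3SnH to carry the chain; the closest known reaction type is the reductive silicon-tethered radical cyclisation of (bromomethyl)dimethylsilyl ethers of allylic alcohols (Nishiyama–Stork cyclisation). The one ring formed, the 1-oxa-2-silacyclopentane O7–Si–C9–C8–C7, closes in the 5-exo-trig mode, which should win over 6-endo attack because that would have to occur at the fully substituted C8' and against the polarity of the enoate. The new stereocentre C8 is controlled by C7: the C7' methylene lies cis to C7 on the alkene, so allylic 1,3-strain keeps H7 in the alkene plane, O7 and Ar then occupy opposite faces, and the short tether can reach C8 only from the O7 face, which puts Ar on C7 and the C8' chain on C8 trans on the new ring (the 7R,8R relation of the target). The step needs this face selectivity and needs ring closure to outrun hydrogen transfer to the uncyclised radical; the first is secured by the (E)-geometry fixed in steps 3 and 6, the second by slow stannane addition at high dilution. C8' is formed without control, which is tolerated because it becomes the epimerisable lactone α-carbon in step 10.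

Step 9
Reactants: 13 methyl 3-Ar-2-[(4S,5R)-5-Ar-2,2-dimethyl-1-oxa-2-silacyclopentan-4-yl]propanoate
Product: 14 methyl (3R,4R)-4-Ar-2-(ArCH2)-4-hydroxy-3-(hydroxymethyl)butanoate (both C2 epimers)
Conditions: 30% aq H2O2, KHCO3, MeOH/THF (1:1), 50 °C
Reagents that add atoms: hydrogen peroxide, OO
Why: Tamao oxidation of the cyclic alkoxysilane (hydroperoxide adds to silicon, C9 migrates from silicon to oxygen, the O7–Si bond is solvolysed) should free the 1,3-diol without fluoride, since silicon already carries an oxygen, so the aryl silyl ethers stay on and C7 and C8 are not involved.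

Step 10
Reactants: 14 methyl (3R,4R)-4-Ar-2-(ArCH2)-4-hydroxy-3-(hydroxymethyl)butanoate
Product: 16 (3R,4R)-4-[(R)-Ar(hydroxy)methyl]-3-(ArCH2)dihydrofuran-2(3H)-one, via lactone epimer mixture 15 (not isolated)
Conditions: DBU, 4 Å molecular sieves, toluene, 60 °C
Reagents that add atoms: none
Why: Base-mediated lactonisation of the primary C9 hydroxyl onto the C9' methyl ester followed by enolisation and reprotonation at C8' (thermodynamic epimerisation of an α,β-disubstituted γ-butyrolactone) should converge on the trans lactone and so set C8' as R, while the isomeric lactone through O7 would force Ar and the hydroxymethyl group cis and is not expected to accumulate.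

Step 11
Reactants: 16 (3R,4R)-4-[(R)-Ar(hydroxy)methyl]-3-(ArCH2)dihydrofuran-2(3H)-one
Product: 17 5-allohydroxymatairesinol, (3R,4R)-3-(4-hydroxy-3-methoxybenzyl)-4-[(R)-hydroxy(4-hydroxy-3-methoxyphenyl)methyl]dihydrofuran-2(3H)-one
Conditions: Bu4NF, AcOH (1:1), THF, 0 °C
Reagents that add atoms: none
Why: Fluoride-mediated cleavage of the two aryl silyl ethers (desilylation) under acetic acid buffering should keep the liberated para-hydroxybenzylic alcohol from ionising to a quinone methide, so C7 is not scrambled and the lactone is untouched.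

Compound list (Ar = 3-methoxy-4-(triisopropylsilyloxy)phenyl)
1 | vanillin (4-hydroxy-3-methoxybenzaldehyde) | O=Cc1ccc(O)c(OC)c1 | starting material
2 | 3-methoxy-4-(triisopropylsilyloxy)benzaldehyde (ArCHO) | O=Cc1ccc(O[Si](C(C)C)(C(C)C)C(C)C)c(OC)c1 | intermediate
3 | methyl propiolate | C#CC(=O)OC | starting material
4 | methyl (S)-4-Ar-4-hydroxybut-2-ynoate | COC(=O)C#C[C@@H](O)c1ccc(O[Si](C(C)C)(C(C)C)C(C)C)c(OC)c1 | intermediate
5 | cyclic alkenylaluminate, sodium salt: aluminium bound to O7 and C8' and to two 2-methoxyethoxy groups, hydride on C8, C7 (R) | COC(=O)C1=C[C@H](c2ccc(O[Si](C(C)C)(C(C)C)C(C)C)c(OC)c2)O[Al-]1(OCCOC)OCCOC.[Na+] | intermediate (not isolated)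
6 | methyl (2Z,4R)-4-Ar-4-hydroxy-2-iodobut-2-enoate | COC(=O)/C(I)=C/[C@@H](O)c1ccc(O[Si](C(C)C)(C(C)C)C(C)C)c(OC)c1 | intermediate
7 | [3-methoxy-4-(triisopropylsilyloxy)phenyl]methanol (ArCH2OH) | OCc1ccc(O[Si](C(C)C)(C(C)C)C(C)C)c(OC)c1 | intermediate
8 | 3-methoxy-4-(triisopropylsilyloxy)benzyl chloride (ArCH2Cl) | ClCc1ccc(O[Si](C(C)C)(C(C)C)C(C)C)c(OC)c1 | intermediate
9 | [3-methoxy-4-(triisopropylsilyloxy)benzyl]zinc chloride | Cl[Zn]Cc1ccc(O[Si](C(C)C)(C(C)C)C(C)C)c(OC)c1 | intermediate (not isolated)
10 | methyl (2E,4R)-4-Ar-2-(ArCH2)-4-hydroxybut-2-enoate | COC(=O)/C(Cc1ccc(O[Si](C(C)C)(C(C)C)C(C)C)c(OC)c1)=C/[C@@H](O)c1ccc(O[Si](C(C)C)(C(C)C)C(C)C)c(OC)c1 | intermediate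
11 | (bromomethyl)chlorodimethylsilane | C[Si](C)(Cl)CBr | starting material
12 | methyl (2E,4R)-4-Ar-2-(ArCH2)-4-{[(bromomethyl)dimethylsilyl]oxy}but-2-enoate (key-step precursor) | COC(=O)/C(Cc1ccc(O[Si](C(C)C)(C(C)C)C(C)C)c(OC)c1)=C/[C@@H](O[Si](C)(C)CBr)c1ccc(O[Si](C(C)C)(C(C)C)C(C)C)c(OC)c1 | intermediate
13 | methyl 3-Ar-2-[(4S,5R)-5-Ar-2,2-dimethyl-1-oxa-2-silacyclopentan-4-yl]propanoate, trans ring, both C2 epimers (key-step product) | COC(=O)C(Cc1ccc(O[Si](C(C)C)(C(C)C)C(C)C)c(OC)c1)[C@@H]1C[Si](C)(C)O[C@H]1c1ccc(O[Si](C(C)C)(C(C)C)C(C)C)c(OC)c1 | intermediate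
14 | methyl (3R,4R)-4-Ar-2-(ArCH2)-4-hydroxy-3-(hydroxymethyl)butanoate, both C2 epimers | COC(=O)C(Cc1ccc(O[Si](C(C)C)(C(C)C)C(C)C)c(OC)c1)[C@H](CO)[C@@H](O)c1ccc(O[Si](C(C)C)(C(C)C)C(C)C)c(OC)c1 | intermediate
15 | (4R)-4-[(R)-Ar(hydroxy)methyl]-3-(ArCH2)dihydrofuran-2(3H)-one, both C3 epimers | COc1cc(CC2C(=O)OC[C@@H]2[C@@H](O)c2ccc(O[Si](C(C)C)(C(C)C)C(C)C)c(OC)c2)ccc1O[Si](C(C)C)(C(C)C)C(C)C | intermediate (not isolated)
16 | (3R,4R)-4-[(R)-Ar(hydroxy)methyl]-3-(ArCH2)dihydrofuran-2(3H)-one | COc1cc(C[C@H]2C(=O)OC[C@@H]2[C@@H](O)c2ccc(O[Si](C(C)C)(C(C)C)C(C)C)c(OC)c2)ccc1O[Si](C(C)C)(C(C)C)C(C)C | intermediate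
17 | 5-allohydroxymatairesinol, (3R,4R)-3-(4-hydroxy-3-methoxybenzyl)-4-[(R)-hydroxy(4-hydroxy-3-methoxyphenyl)methyl]dihydrofuran-2(3H)-one (7R,8R,8'R) | COc1cc(C[C@H]2C(=O)OC[C@@H]2[C@@H](O)c2ccc(O)c(OC)c2)ccc1O | target

Total step count: 11. Longest linear sequence: 9 steps (1, 2, 3, 6, 7, 8, 9, 10, 11); steps 4 and 5 form a two-step branch from 2.

Steps most likely to fail

Step 8. Hydrogen transfer to the α-silyl radical may overtake ring closure, the chain may stall at the hindered, fully substituted C8' radical, or face selectivity at C8 may be eroded. The fallback moves the benzyl group to the end, so that the radical meets a plain acrylate. It sets out from 4 and comes back at 16. Quenching the hydroalumination of 4 with water instead of iodine (NaAlH2(OCH2CH2OMe)2, THF, -72 °C) should give methyl (2E,4R)-4-Ar-4-hydroxybut-2-enoate F1. Silylation with 11 gives the bromomethylsilyl ether methyl (2E,4R)-4-Ar-4-{[(bromomethyl)dimethylsilyl]oxy}but-2-enoate F2. Tin hydride cyclisation gives the silacycle methyl 2-[(4S,5R)-5-Ar-2,2-dimethyl-1-oxa-2-silacyclopentan-4-yl]acetate F3. Tamao oxidation gives the diol ester methyl (3R,4R)-4-Ar-4-hydroxy-3-(hydroxymethyl)butanoate F4, which closes to the hydroxy lactone (4R)-4-[(R)-Ar(hydroxy)methyl]dihydrofuran-2(3H)-one F5. The dianion of F5 (LiN(iPr)2, 2.2 equiv, THF, -78 °C) is alkylated with 8 in the presence of Bu4NI, anti to the C8 substituent, to give 16. The price is that face selectivity at C8 then rests on the ring-closure preference alone, since the alkene no longer carries a cis substituent.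

Step 2. With the electron-rich aldehyde the catalysed addition may be slow enough for an unselective background addition to lower the enantiomeric purity. The fallback sets the carbinol by reagent-controlled reduction instead of addition; it sets out from 4 of insufficient purity and comes back at 4. Oxidation with MnO2 in CH2Cl2 gives the ynone methyl 4-Ar-4-oxobut-2-ynoate F6. Midland reduction with (S)-Alpine-Borane (B-isopinocampheyl-9-borabicyclo[3.3.1]nonane from (-)-α-pinene), in which the slim alkynyl group takes the small-group role, should return (S)-4.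

Step 10. The acyl group may migrate to O7 (translactonisation), equilibration at C8' may stay incomplete, or an aryl silyl ether may be lost to the amidine base. The fallback blocks O7 before the base treatment; it sets out from 14 and comes back at 17. A catalytic amount of DBU at 0 °C closes 14 to 15, and the reaction is stopped before equilibration. Et3SiCl and imidazole in CH2Cl2 give the O7-triethylsilyl ether of the lactone mixture, (4R)-4-[(R)-Ar(triethylsilyloxy)methyl]-3-(ArCH2)dihydrofuran-2(3H)-one F7. DBU in toluene equilibrates F7 to the trans lactone (3R,4R)-4-[(R)-Ar(triethylsilyloxy)methyl]-3-(ArCH2)dihydrofuran-2(3H)-one F8, in which acyl transfer to O7 is impossible. Bu4NF/AcOH then removes all three silyl groups to give 17.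

Further compounds
F1 | step 8 | methyl (2E,4R)-4-Ar-4-hydroxybut-2-enoate | COC(=O)/C=C/[C@@H](O)c1ccc(O[Si](C(C)C)(C(C)C)C(C)C)c(OC)c1
F2 | step 8 | methyl (2E,4R)-4-Ar-4-{[(bromomethyl)dimethylsilyl]oxy}but-2-enoate | COC(=O)/C=C/[C@@H](O[Si](C)(C)CBr)c1ccc(O[Si](C(C)C)(C(C)C)C(C)C)c(OC)c1
F3 | step 8 | methyl 2-[(4S,5R)-5-Ar-2,2-dimethyl-1-oxa-2-silacyclopentan-4-yl]acetate | COC(=O)C[C@@H]1C[Si](C)(C)O[C@H]1c1ccc(O[Si](C(C)C)(C(C)C)C(C)C)c(OC)c1
F4 | step 8 | methyl (3R,4R)-4-Ar-4-hydroxy-3-(hydroxymethyl)butanoate | COC(=O)C[C@H](CO)[C@@H](O)c1ccc(O[Si](C(C)C)(C(C)C)C(C)C)c(OC)c1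
F5 | step 8 | (4R)-4-[(R)-Ar(hydroxy)methyl]dihydrofuran-2(3H)-one | C1C(=O)OC[C@@H]1[C@@H](O)c1ccc(O[Si](C(C)C)(C(C)C)C(C)C)c(OC)c1
F6 | step 2 | methyl 4-Ar-4-oxobut-2-ynoate | COC(=O)C#CC(=O)c1ccc(O[Si](C(C)C)(C(C)C)C(C)C)c(OC)c1
F7 | step 10 | (4R)-4-[(R)-Ar(triethylsilyloxy)methyl]-3-(ArCH2)dihydrofuran-2(3H)-one, both C3 epimers | COc1cc(CC2C(=O)OC[C@@H]2[C@@H](O[Si](CC)(CC)CC)c2ccc(O[Si](C(C)C)(C(C)C)C(C)C)c(OC)c2)ccc1O[Si](C(C)C)(C(C)C)C(C)C
F8 | step 10 | (3R,4R)-4-[(R)-Ar(triethylsilyloxy)methyl]-3-(ArCH2)dihydrofuran-2(3H)-one | COc1cc(C[C@H]2C(=O)OC[C@@H]2[C@@H](O[Si](CC)(CC)CC)c2ccc(O[Si](C(C)C)(C(C)C)C(C)C)c(OC)c2)ccc1O[Si](C(C)C)(C(C)C)C(C)C
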